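The data are calculated on assumed constants, and the scatter is random.

At early times each flask, closed and stirred, with substrate and coupling partner joining to product under free catalyst, looks healthy. Over the first 2.4 min the readings give product at 0.0334 M min⁻¹ in the oak run, at 0.0453 M min⁻¹ in the ash run, charged with 1.60 M of substrate, at 0.0212 M min⁻¹ in the cedar run, and at 0.0273 M min⁻¹ in the maple run, with 2.40 M of coupling partner, which is slower than the oak run, so over this first stretch more coupling partner goes with less speed.

| flask | substrate | coupling partner | free catalyst | time |
|---|---|---|---|---|
| oak | 0.800 M | 0.800 M | 0.0160 M |  |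
| cedar | 0.480 M | 0.480 M | 0.0160 M |  |
| ash | 1.60 M | 0.800 M | 0.0160 M |  |
| maple | 0.800 M | 2.40 M | 0.0160 M |  |
| birch | 0.800 M | 2.40 M | 0.0320 M | 59 min |

| oak run: time / min | oak run: [product] / M | cedar run: time / min | cedar run: [product] / M | ash run: time / min | ash run: [product] / M | maple run: time / min | maple run: [product] / M |
|---|---|---|---|---|---|---|---|
| 2.4 | 0.0801 | 2.4 | 0.0509 | 2.4 | 0.1088 | 2.4 | 0.0656 |
| 3.7 | 0.1207 | 3.7 | 0.0742 | 3.7 | 0.1664 | 3.7 | 0.0949 |
| 5.9 | 0.1837 | 5.9 | 0.1122 | 5.9 | 0.2525 | 5.9 | 0.1479 |
| 9.4 | 0.2682 | 9.4 | 0.1690 | 9.4 | 0.3644 | 9.4 | 0.2194 |
| 15 | 0.3714 | 15 | 0.2318 | 15 | 0.5042 | 15 | 0.3080 |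
| 24 | 0.4775 | 24 | 0.3029 | 24 | 0.6326 | 24 | 0.3977 |
| 37 | 0.5490 | 37 | 0.3525 | 37 | 0.7156 | 37 | 0.4723 |
| 59 | 0.5932 | 59 | 0.3817 | 59 | 0.7642 | 59 | 0.5110 |

(each reading ± 0.002 M)

- Overall: substrate + coupling partner -> product, with free catalyst as catalyst.
- Constant volume, constant temperature.
- Readings of a species count what is bound in complexes too.
- An order is taken over about fifteen percent of the charge, up and down.

- the power of [coupling partner] that the first rate follows, about the charge of the oak run; measure it at two percent of substrate made into product
- the power of [substrate] that the first rate follows, about the charge of the oak run; measure it at two percent of substrate made into product (one fixed amount of product, the same in the runs compared)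
- the cedar run starts with 0.320 M less of substrate and of coupling partner than the oak run, and with no product. Compared where both hold the same amount of substrate, once fifteen percent of what the cedar run was charged with has turned into product, is the cedar run faster, slower or alike (within a tenth)?
- product in the birch run at 59 min, as a share of the substrate charged

The next rung of the ladder is the half-life of the substrate, and the maple run holds 0.3977 M of product at 24 min, about half of its charge. With a steady catalyst and a rate following the unmade substrate, each further halving would take that same time, and 59 min would hold 2.46 half-lives. So we count them from the readings: the half-life count, the logarithm to base two of the charge over what is still unmade, comes to 1.47 for the maple run at 59 min, less than that steady figure.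

The slowest rung shows in the last interval of the maple run, where product grows at 0.00176 M min⁻¹. That is 6.45 % of the rate over the first 2.4 min, while 36.1 % of the substrate is still unmade, so the rate has fallen further than the substrate, and we read a catalyst wearing out over tens of minutes.

The birch run holds twice the catalyst of the maple run on the same substrate and coupling partner. Our own reckoning is that if the catalyst wears on a steady clock, twice the catalyst does twice the work in the same time, so the count becomes 2.94 and the product 87.0 % of the charge.

The forecast gives orders of 0.1 in coupling partner and 0.55 in substrate, calls the cedar run faster, and puts the birch run at 88 %, reasoning that “Assuming first-order death and first-order catalyst, birch has twice maple's integrated catalyst exposure.” That doubling is the premise of our count too, so we take the closeness of the two as no check.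

    free catalyst + substrate ⇌ catalyst-substrate complex (6.480 L mol⁻¹ min⁻¹, 1.416 min⁻¹)
    catalyst-substrate complex + coupling partner → product + free catalyst (15.48 L mol⁻¹ min⁻¹)
    free catalyst + product → spent catalyst + product (0.1158 L mol⁻¹ min⁻¹)
    substrate + coupling partner ⇌ idle substrate-reagent adduct, settled at all times (0.8780 L mol⁻¹)

The flask gives orders of 0.16 and 0.70, the cedar run faster, and the birch run 80.3 %, lower than the forecast, which is a count of 2.34 half-lives against our 2.94. The count falls short because product kills free catalyst while the idle substrate-reagent adduct holds substrate back. The birch run without the killing step reaches 99.0 %, a count of 6.64, and without the adduct it reaches 95.3 %.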